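**Plan**
- Cuts: the triene single bond next to the C4 alkene (Stille) and the ring C2–N bond (copper amidation of a 2-iodoenone) release the two polyene amides. The epoxide C6–O bond goes back to a trans-5,6-diol, the ring alkene C2=C3 to a dienone (metathesis), and the C4–vinyl, C4–alkynyl and C1–vinyl bonds to D-tartrate.
- Enabling feature: C1, C6, C5 and C4 of the six-membered ring carry four oxygen atoms in a row, i.e. tartaric acid with one carbon added at each end, and the only C=C of that ring, C2=C3, joins the two added carbons.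
- Forward order: tartrate diamide → C4 ynone → C4 carbinol → C1 vinyl ketone → cyclohexenone ring by metathesis → epoxide ring by displacement at C6 → C2 iodide → C2 amide → alkenylstannane → triene by coupling with the separately made iododienamide.
- Stereochemistry: C5 and C6 come from D-tartrate (C6 is inverted once when the epoxide closes); C4 comes from a chelation-controlled vinyl addition. Alkene geometry comes from Horner–Wadsworth–Emmons and Takai olefinations, syn-hydrostannation and stereoretentive couplings.

Key step: step 5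

Remark: the acylaminocyclopentanedione is written as the enol tautomer of the target SMILES (both enol forms are identical by symmetry); N,O-dimethylhydroxylamine hydrochloride, (E)-4-methylpent-2-enal, triethyl 4-phosphonocrotonate and ethyl (E)-4-oxobut-2-enoate are taken as purchased.

**Route**

Step 1
Reactants: 1 dimethyl 2,3-O-isopropylidene-D-tartrate
Product: 2 (4S,5S)-N4,N5-dimethoxy-N4,N5,2,2-tetramethyl-1,3-dioxolane-4,5-dicarboxamide
Conditions: MeNH(OMe)·HCl, i-PrMgCl, THF, −20 → 0 °C
Reagents that add atoms: N,O-dimethylhydroxylamine hydrochloride, CNOC.Cl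
Why: Aminolysis of both esters by the chloromagnesium amide of N,O-dimethylhydroxylamine (Weinreb amide formation) runs at low temperature, and the trans-dioxolane stereocentres are safe because trans is also the thermodynamically preferred arrangement.

Step 2
Reactants: 2 bis-Weinreb amide; 3 triisopropylsilylacetylene
Product: 4 (4S,5S)-N-methoxy-N,2,2-trimethyl-5-[3-(triisopropylsilyl)prop-2-ynoyl]-1,3-dioxolane-4-carboxamide
Conditions: 3, n-BuLi, THF, −78 °C; then 2 (1 equiv), −78 → −40 °C; aq. NH4Cl
Reagents that add atoms: none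
Why: Weinreb ketone synthesis: one equivalent of the lithium acetylide adds once to one of the two equivalent amide groups and the ketone appears only on work-up, so the C2-symmetric diamide is desymmetrised to the mono-ynone and unreacted 2 can be recycled.

Step 3
Reactants: 4 ynone amide; 5 vinylmagnesium bromide
Product: 6 (4S,5S)-5-[(3R)-3-hydroxy-5-(triisopropylsilyl)pent-1-en-4-yn-3-yl]-N-methoxy-N,2,2-trimethyl-1,3-dioxolane-4-carboxamide
Conditions: MgBr2·OEt2, CH2Cl2, −78 °C; then 5 (THF solution), −78 °C; aq. NH4Cl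
Reagents that add atoms: none
Why: Cram-chelate addition of a Grignard reagent to an alpha-alkoxy ketone: magnesium bridges the ketone oxygen and the neighbouring dioxolane oxygen O5, vinyl enters from the face of the C5 hydrogen and so sets C4 as R with its hydroxyl anti to O5, while at −78 °C the Weinreb amide is not attacked and the bulky silyl group blocks conjugate addition.

Step 4
Reactants: 6 tertiary carbinol amide; 5 vinylmagnesium bromide
Product: 7 1-{(4S,5S)-5-[(3R)-3-hydroxy-5-(triisopropylsilyl)pent-1-en-4-yn-3-yl]-2,2-dimethyl-1,3-dioxolan-4-yl}prop-2-en-1-one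
Conditions: 5 (3 equiv), THF, −78 → 0 °C; inverse quench into cold 1 M HCl
Reagents that add atoms: none
Why: Weinreb ketone synthesis with the vinyl Grignard reagent (one equivalent is spent on the tertiary hydroxyl); the acidic inverse quench protonates the released amine before it can add to the new vinyl ketone, and the trans-dioxolane keeps the C4 hydroxyl from closing onto C1.

Step 5
Reactants: 7 dienone carbinol
Product: 8 (3aS,4R,7aS)-4-hydroxy-2,2-dimethyl-4-[(triisopropylsilyl)ethynyl]-3a,7a-dihydro-1,3-benzodioxol-7(4H)-one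
Conditions: second-generation Grubbs catalyst (H2IMes)(PCy3)Cl2Ru=CHPh (5 mol%), CH2Cl2 (5 mM), 40 °C
Reagents that add atoms: none
Why: The ruthenium benzylidene first exchanges onto the less electron-poor C4 vinyl group, and the new alkylidene adds across the vinyl ketone by [2+2] cycloaddition; cycloreversion of the ruthenacyclobutane forms the C2=C3 bond, returns a ruthenium methylidene and releases ethene, whose escape drives the closure. The closest known reaction type is ring-closing metathesis of tartrate- and sugar-derived 1,7-dienes to conduritol-type cyclohexenes and of acyclic dienones to cyclohex-2-enones. The six-membered carbocycle closes by joining the two alkene termini C3 and C2 of the 1,7-diene, helped by the trans-dioxolane, which holds C4 and C1 gauche and within reach. No stereocentre is formed; C4, C5 and C6 pass through unchanged because the medium is neutral. The selectivity needed is diene over enyne metathesis and ring closure over dimerisation: the triisopropylsilyl group shields the alkyne from the alkylidene, an alkylidene at C3 cannot cyclise onto the alkyne on its own carbon, and high dilution disfavours cross-metathesis.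

Step 6
Reactants: 8 cyclohexenone trans-acetonide
Product: 9 (4R,5S,6S)-4,5,6-trihydroxy-4-[(triisopropylsilyl)ethynyl]cyclohex-2-en-1-one
Conditions: CF3CO2H/H2O (9:1), 0 °C
Reagents that add atoms: none
Why: Acid-catalysed acetal hydrolysis, fast for the strained trans-fused dioxolane, whereas the C4 carbinol resists ionisation because its cation would be conjugated with the electron-poor enone.

Step 7
Reactants: 9 triol enone
Product: 11 (1R,5R,6S)-5-hydroxy-5-[(triisopropylsilyl)ethynyl]-7-oxabicyclo[4.1.0]hept-3-en-2-one, via C6 tosylate 10 (not isolated)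
Conditions: TsCl (1.1 equiv), Et3N, Me3N·HCl (cat.), CH2Cl2, −20 → 0 °C; then DBU, 0 °C
Reagents that add atoms: p-toluenesulfonyl chloride, Cc1ccc(cc1)S(Cl)(=O)=O (sulfonyl group of 10, lost again in 11)
Why: Regioselective sulfonylation of the more acidic and less hindered alpha-ketol hydroxyl at C6 (the C5 hydroxyl is flanked by the quaternary C4, the tertiary hydroxyl is inert) followed by intramolecular SN2 displacement by the trans C5 oxygen (Darzens-type closure of a beta-hydroxy ketone with an alpha leaving group) inverts C6 and places the cis-fused epoxide on the face opposite the C4 hydroxyl.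

Step 8
Reactants: 11 epoxy enone
Product: 12 (1R,5R,6S)-5-hydroxy-3-iodo-5-[(triisopropylsilyl)ethynyl]-7-oxabicyclo[4.1.0]hept-3-en-2-one
Conditions: I2, pyridine/CH2Cl2 (1:1), 0 °C → rt, dark
Reagents that add atoms: iodine, II
Why: Amine-mediated alpha-iodination of an enone (Baylis–Hillman-type sequence: pyridine adds to C3, the enolate is iodinated at C2, pyridine leaves), a reaction known for 4-oxygenated 5,6-epoxycyclohex-2-enones; epoxide, silyl alkyne and tertiary hydroxyl are inert to iodine.

Step 9
Reactants: 13 (E)-4-methylpent-2-enal; 14 triethyl (E)-4-phosphonocrotonate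
Product: 15 ethyl (2E,4E,6E)-8-methylnona-2,4,6-trienoate
Conditions: LiN(SiMe3)2, THF, −78 → 0 °C
Reagents that add atoms: none
Why: Vinylogous Horner–Wadsworth–Emmons olefination, in which the stabilised phosphonate anion should form the new C4=C5 bond with E geometry and leave the two existing E alkenes untouched.

Step 10
Reactants: 15 trienoate
Product: 16 (2E,4E,6E)-8-methylnona-2,4,6-trienamide
Conditions: AlMe3, NH4Cl, toluene, 0 → 50 °C
Reagents that add atoms: ammonium chloride, [NH4+].[Cl-]
Why: Weinreb aminolysis: the aluminium amide formed from AlMe3 and NH4Cl attacks the ester carbonyl directly and gives the primary amide without conjugate addition to the triene.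

Step 11
Reactants: 12 iodo epoxy enone; 16 trienamide
Product: 17 (2E,4E,6E)-N-{(1R,5R,6S)-5-hydroxy-2-oxo-5-[(triisopropylsilyl)ethynyl]-7-oxabicyclo[4.1.0]hept-3-en-3-yl}-8-methylnona-2,4,6-trienamide
Conditions: CuI (10 mol%), MeNHCH2CH2NHMe (20 mol%), Cs2CO3, THF, 40 °C, dark
Reagents that add atoms: none
Why: Copper-catalysed Goldberg-type amidation of a vinyl iodide: the diamine-ligated copper amidate inserts into the activated C2–I bond and reductive elimination forms the C2–N bond with the alkene in place, while the mild heterogeneous base and low temperature are chosen to spare the epoxide and the silyl alkyne.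

Step 12
Reactants: 17 silyl alkyne amide
Product: 18 (2E,4E,6E)-N-[(1R,5R,6S)-5-ethynyl-5-hydroxy-2-oxo-7-oxabicyclo[4.1.0]hept-3-en-3-yl]-8-methylnona-2,4,6-trienamide
Conditions: Bu4NF, AcOH, THF, 0 °C
Reagents that add atoms: none
Why: Fluoride-induced cleavage of the C(sp)–Si bond, buffered with acetic acid so that the epoxy ketone and the anti hydroxy epoxide (prone to Payne migration) do not meet a strong base.

Step 13
Reactants: 18 terminal alkyne
Product: 19 (2E,4E,6E)-N-{(1R,5R,6S)-5-hydroxy-2-oxo-5-[(E)-2-(tributylstannyl)ethenyl]-7-oxabicyclo[4.1.0]hept-3-en-3-yl}-8-methylnona-2,4,6-trienamide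
Conditions: Bu3SnH (slow addition), PdCl2(PPh3)2 (3 mol%), THF, 0 °C
Reagents that add atoms: tributyltin hydride, CCCC[SnH](CCCC)CCCC
Why: Palladium-catalysed syn hydrostannation of a terminal alkyne, in which the quaternary carbinol directs tin to the terminal carbon and gives the (E)-alkenylstannane, and slow addition of the hydride at 0 °C keeps the fast alkyne addition ahead of any reduction of the hindered enone.

Step 14
Reactants: 20 ethyl (E)-4-oxobut-2-enoate
Product: 21 ethyl (2E,4E)-5-iodopenta-2,4-dienoate
Conditions: CHI3, CrCl2, THF, 0 °C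
Reagents that add atoms: iodoform, IC(I)I
Why: Takai olefination: the geminal dichromium species from iodoform adds to the aldehyde and eliminates to the (E)-vinyl iodide, and the enoate is inert to CrCl2.

Step 15
Reactants: 21 iodo dienoate
Product: 22 (2E,4E)-5-iodopenta-2,4-dienoic acid
Conditions: LiOH, THF/H2O, 0 °C → rt; then 1 M HCl
Reagents that add atoms: lithium hydroxide, [Li+].[OH-]
Why: Ester saponification, to which the vinyl iodide and the diene are stable in the cold.

Step 16
Reactants: 23 cyclopentane-1,3-dione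
Product: 24 2-nitrocyclopentane-1,3-dione
Conditions: fuming HNO3, Et2O, 0 °C
Reagents that add atoms: nitric acid, O[N+](=O)[O-]
Why: Electrophilic nitration of the enol of a cyclic 1,3-dione at C2, its only nucleophilic carbon.

Step 17
Reactants: 24 nitro dione
Product: 25 2-amino-3-hydroxycyclopent-2-en-1-one hydrochloride
Conditions: H2 (1 atm), Pd/C (10%), HCl, EtOH, rt
Reagents that add atoms: hydrogen chloride, Cl
Why: Catalytic hydrogenation of the nitro group to the amine, which is trapped as its hydrochloride so that the 2-amino-1,3-dione cannot condense with itself.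

Step 18
Reactants: 22 iodo dienoic acid; 25 aminocyclopentenone hydrochloride
Product: 27 (2E,4E)-N-(2-hydroxy-5-oxocyclopent-1-en-1-yl)-5-iodopenta-2,4-dienamide, via acid chloride 26 (not isolated)
Conditions: (COCl)2, DMF (cat.), CH2Cl2, 0 °C → rt; then 25, pyridine, CH2Cl2, 0 °C → rt
Reagents that add atoms: oxalyl chloride, O=C(Cl)C(Cl)=O (chlorine of 26, lost again in 27)
Why: Acid chloride formation and N-acylation (Schotten–Baumann type); the amine is more nucleophilic than the enol oxygen, and pyridine is too weak a base to turn the dienoyl chloride into a vinylketene.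

Step 19
Reactants: 19 alkenylstannane; 27 iododienamide
Product: 28 target compound CNP0215439.3
Conditions: PdCl2(MeCN)2 (10 mol%), DMF, rt, dark
Reagents that add atoms: none
Why: Stille coupling: insertion of zerovalent palladium into the dienyl C–I bond, tin-to-palladium transfer of the alkenyl group and reductive elimination all proceed with retention of alkene geometry, so the all-E triene should form under neutral conditions at room temperature without touching any stereocentre.

**Compound list**

1 | dimethyl 2,3-O-isopropylidene-D-tartrate | COC(=O)[C@H]1OC(C)(C)O[C@@H]1C(=O)OC | starting material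
2 | (4S,5S)-N4,N5-dimethoxy-N4,N5,2,2-tetramethyl-1,3-dioxolane-4,5-dicarboxamide | CON(C)C(=O)[C@H]1OC(C)(C)O[C@@H]1C(=O)N(C)OC | intermediate
3 | triisopropylsilylacetylene | C#C[Si](C(C)C)(C(C)C)C(C)C | starting material
4 | (4S,5S)-N-methoxy-N,2,2-trimethyl-5-[3-(triisopropylsilyl)prop-2-ynoyl]-1,3-dioxolane-4-carboxamide | CC(C)[Si](C(C)C)(C(C)C)C#CC(=O)[C@H]1OC(C)(C)O[C@@H]1C(=O)N(C)OC | intermediate
5 | vinylmagnesium bromide | C=C[Mg]Br | starting material
6 | (4S,5S)-5-[(3R)-3-hydroxy-5-(triisopropylsilyl)pent-1-en-4-yn-3-yl]-N-methoxy-N,2,2-trimethyl-1,3-dioxolane-4-carboxamide | C=C[C@@](O)(C#C[Si](C(C)C)(C(C)C)C(C)C)[C@H]1OC(C)(C)O[C@@H]1C(=O)N(C)OC | intermediate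
7 | 1-{(4S,5S)-5-[(3R)-3-hydroxy-5-(triisopropylsilyl)pent-1-en-4-yn-3-yl]-2,2-dimethyl-1,3-dioxolan-4-yl}prop-2-en-1-one | C=C[C@@](O)(C#C[Si](C(C)C)(C(C)C)C(C)C)[C@H]1OC(C)(C)O[C@@H]1C(=O)C=C | intermediate
8 | (3aS,4R,7aS)-4-hydroxy-2,2-dimethyl-4-[(triisopropylsilyl)ethynyl]-3a,7a-dihydro-1,3-benzodioxol-7(4H)-one | O=C1C=C[C@@](O)(C#C[Si](C(C)C)(C(C)C)C(C)C)[C@H]2OC(C)(C)O[C@H]12 | intermediate
9 | (4R,5S,6S)-4,5,6-trihydroxy-4-[(triisopropylsilyl)ethynyl]cyclohex-2-en-1-one | O=C1C=C[C@@](O)(C#C[Si](C(C)C)(C(C)C)C(C)C)[C@@H](O)[C@@H]1O | intermediate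
10 | (1S,5R,6S)-5,6-dihydroxy-2-oxo-5-[(triisopropylsilyl)ethynyl]cyclohex-3-en-1-yl 4-methylbenzenesulfonate | O=C1C=C[C@@](O)(C#C[Si](C(C)C)(C(C)C)C(C)C)[C@@H](O)[C@@H]1OS(=O)(=O)c1ccc(C)cc1 | intermediate
11 | (1R,5R,6S)-5-hydroxy-5-[(triisopropylsilyl)ethynyl]-7-oxabicyclo[4.1.0]hept-3-en-2-one | O=C1C=C[C@@](O)(C#C[Si](C(C)C)(C(C)C)C(C)C)[C@H]2O[C@@H]12 | intermediate
12 | (1R,5R,6S)-5-hydroxy-3-iodo-5-[(triisopropylsilyl)ethynyl]-7-oxabicyclo[4.1.0]hept-3-en-2-one | O=C1C(I)=C[C@@](O)(C#C[Si](C(C)C)(C(C)C)C(C)C)[C@H]2O[C@@H]12 | intermediate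
13 | (E)-4-methylpent-2-enal | CC(C)/C=C/C=O | starting material
14 | triethyl (E)-4-phosphonocrotonate | CCOC(=O)/C=C/CP(=O)(OCC)OCC | starting material
15 | ethyl (2E,4E,6E)-8-methylnona-2,4,6-trienoate | CC(C)/C=C/C=C/C=C/C(=O)OCC | intermediate
16 | (2E,4E,6E)-8-methylnona-2,4,6-trienamide | CC(C)/C=C/C=C/C=C/C(N)=O | intermediate
17 | (2E,4E,6E)-N-{(1R,5R,6S)-5-hydroxy-2-oxo-5-[(triisopropylsilyl)ethynyl]-7-oxabicyclo[4.1.0]hept-3-en-3-yl}-8-methylnona-2,4,6-trienamide | CC(C)/C=C/C=C/C=C/C(=O)NC1=C[C@@](O)(C#C[Si](C(C)C)(C(C)C)C(C)C)[C@H]2O[C@H]2C1=O | intermediate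
18 | (2E,4E,6E)-N-[(1R,5R,6S)-5-ethynyl-5-hydroxy-2-oxo-7-oxabicyclo[4.1.0]hept-3-en-3-yl]-8-methylnona-2,4,6-trienamide | CC(C)/C=C/C=C/C=C/C(=O)NC1=C[C@@](O)(C#C)[C@H]2O[C@H]2C1=O | intermediate
19 | (2E,4E,6E)-N-{(1R,5R,6S)-5-hydroxy-2-oxo-5-[(E)-2-(tributylstannyl)ethenyl]-7-oxabicyclo[4.1.0]hept-3-en-3-yl}-8-methylnona-2,4,6-trienamide | CC(C)/C=C/C=C/C=C/C(=O)NC1=C[C@@](O)(/C=C/[Sn](CCCC)(CCCC)CCCC)[C@H]2O[C@H]2C1=O | intermediate
20 | ethyl (E)-4-oxobut-2-enoate | CCOC(=O)/C=C/C=O | starting material
21 | ethyl (2E,4E)-5-iodopenta-2,4-dienoate | CCOC(=O)/C=C/C=C/I | intermediate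
22 | (2E,4E)-5-iodopenta-2,4-dienoic acid | OC(=O)/C=C/C=C/I | intermediate
23 | cyclopentane-1,3-dione | O=C1CCC(=O)C1 | starting material
24 | 2-nitrocyclopentane-1,3-dione | O=C1CCC(=O)C1[N+](=O)[O-] | intermediate
25 | 2-amino-3-hydroxycyclopent-2-en-1-one hydrochloride | NC1=C(O)CCC1=O.Cl | intermediate
26 | (2E,4E)-5-iodopenta-2,4-dienoyl chloride | ClC(=O)/C=C/C=C/I | intermediate
27 | (2E,4E)-N-(2-hydroxy-5-oxocyclopent-1-en-1-yl)-5-iodopenta-2,4-dienamide | O=C(/C=C/C=C/I)NC1=C(O)CCC1=O | intermediate
28 | (2E,4E,6E)-N-[(1R,5S,6S)-5-hydroxy-5-{(1E,3E,5E)-7-[(2-hydroxy-5-oxocyclopent-1-en-1-yl)amino]-7-oxohepta-1,3,5-trien-1-yl}-2-oxo-7-oxabicyclo[4.1.0]hept-3-en-3-yl]-8-methylnona-2,4,6-trienamide | CC(C)/C=C/C=C/C=C/C(=O)NC1=C[C@@](O)(/C=C/C=C/C=C/C(=O)NC2=C(O)CCC2=O)[C@H]2O[C@H]2C1=O | target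

**Count**
Total: 19 steps. Longest linear sequence: 12 steps (steps 1–8, 11–13 and 19).

**Steps most likely to fail**

Step 11. Under the carbonate base the free C4 hydroxyl may attack the neighbouring epoxide (Payne-type migration), or the epoxy ketone may degrade faster than copper couples the hindered iodide. The fallback moves C–N bond formation ahead of epoxide formation. It sets out from enone acetonide 8: iodination with I2/pyridine should give (3aS,4R,7aS)-4-hydroxy-6-iodo-2,2-dimethyl-4-[(triisopropylsilyl)ethynyl]-3a,7a-dihydro-1,3-benzodioxol-7(4H)-one F1. The same CuI/diamine coupling with 16, now on a substrate without an epoxide, should give the amido enone acetonide F2. Aqueous CF3CO2H then frees the amido triol F3. Sulfonylation at the C6 hydroxyl (TsCl, Et3N) gives the C6 tosylate F4, which DBU closes to the epoxide, and the route is rejoined at 17.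

Step 7. Sulfonylation may also occur at the C5 hydroxyl, and the alpha-sulfonyloxy ketone may enolise and eliminate before the ring closes. The fallback is a Mitsunobu cyclodehydration of triol 9 (PPh3, diisopropyl azodicarboxylate, THF, 0 °C), which leads directly to 11. Both hydroxyls enter a dioxaphosphorane reversibly, and the product is decided by which carbon undergoes SN2 attack faster: the ketone-activated C6 rather than the neopentyl-like C5. No sulfonate has to be placed selectively and no base is present. The fallback sets out from 9 and returns at 11; no further compound arises (none F0).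

Step 3. The vinyl reagent may follow the non-chelated Felkin–Anh trajectory, or a chelate through the more remote dioxolane oxygen, giving poor or reversed facial selectivity at C4. The fallback exchanges the order in which the two C4 substituents arrive. From diamide 2, one equivalent of 5 (THF, −78 → 0 °C, acidic inverse quench) should give (4S,5S)-5-acryloyl-N-methoxy-N,2,2-trimethyl-1,3-dioxolane-4-carboxamide F5. The lithium acetylide made from 3 is then added in THF at −78 °C without magnesium salt, where the Felkin–Anh face is expected. Because resident and incoming groups have changed places, this face gives the required (R)-carbinol 6, where the route is rejoined.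

**Further compounds**

F1 | step 11 | (3aS,4R,7aS)-4-hydroxy-6-iodo-2,2-dimethyl-4-[(triisopropylsilyl)ethynyl]-3a,7a-dihydro-1,3-benzodioxol-7(4H)-one | O=C1C(I)=C[C@@](O)(C#C[Si](C(C)C)(C(C)C)C(C)C)[C@H]2OC(C)(C)O[C@H]12
F2 | step 11 | (2E,4E,6E)-N-{(3aS,4R,7aS)-4-hydroxy-2,2-dimethyl-7-oxo-4-[(triisopropylsilyl)ethynyl]-3a,4,7,7a-tetrahydro-1,3-benzodioxol-6-yl}-8-methylnona-2,4,6-trienamide | CC(C)/C=C/C=C/C=C/C(=O)NC1=C[C@@](O)(C#C[Si](C(C)C)(C(C)C)C(C)C)[C@H]2OC(C)(C)O[C@@H]2C1=O
F3 | step 11 | (2E,4E,6E)-N-{(3R,4S,5S)-3,4,5-trihydroxy-6-oxo-3-[(triisopropylsilyl)ethynyl]cyclohex-1-en-1-yl}-8-methylnona-2,4,6-trienamide | CC(C)/C=C/C=C/C=C/C(=O)NC1=C[C@@](O)(C#C[Si](C(C)C)(C(C)C)C(C)C)[C@@H](O)[C@H](O)C1=O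
F4 | step 11 | (1S,5R,6S)-5,6-dihydroxy-3-[(2E,4E,6E)-8-methylnona-2,4,6-trienamido]-2-oxo-5-[(triisopropylsilyl)ethynyl]cyclohex-3-en-1-yl 4-methylbenzenesulfonate | CC(C)/C=C/C=C/C=C/C(=O)NC1=C[C@@](O)(C#C[Si](C(C)C)(C(C)C)C(C)C)[C@@H](O)[C@H](OS(=O)(=O)c2ccc(C)cc2)C1=O
F0 | step 7 | none | none
F5 | step 3 | (4S,5S)-5-acryloyl-N-methoxy-N,2,2-trimethyl-1,3-dioxolane-4-carboxamide | C=CC(=O)[C@H]1OC(C)(C)O[C@@H]1C(=O)N(C)OC
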